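**Plan**

1. Retrosynthesis: cut the C3–O ester bond to the feruloyl group, then C4–C4a of ring C, then the O1–C2 aryl ether, then the oxirane and the C2–C3 bond (vinyl anion plus B-ring aldehyde).
2. Enabling feature: C4 is a bare CH2 bonded to C4a, and C4a of ring A is ortho to O1 and ortho/para to the 5- and 7-oxygens. Ring C can therefore close by Friedel–Crafts attack of C4a on the terminal carbon of a C3–C4 oxirane that already carries the C3 oxygen.
3. Forward: rings A and B are bought (phloroglucinol, a 4-O-methylgallate). The B-ring aldehyde is taken to the vinyl carbinol, the epoxy alcohol and the O1–C2 ether to ring A; ring C then closes through C4–C4a, followed by 3-O-feruloylation and global desilylation.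
4. Stereochemistry: C3 comes from a titanium/L-(+)-tartrate kinetic-resolution epoxidation (erythro epoxy alcohol). C2 comes from Mitsunobu inversion with the ring-A phenol (erythro to threo, hence 2,3-cis). Neither centre is touched in the ring closure, and the E-alkene is carried in from ferulic acid.
5. All phenols travel as silyl ethers, so the last step is a buffered fluoride treatment that spares the cinnamate ester and its C=C bond.

Key step: step 8

Remark: methyl 3,5-dihydroxy-4-methoxybenzoate (the methyl ester of 4-O-methylgallic acid) is assumed to be a catalogue chemical. TBS = tert-butyldimethylsilyl. Flavan numbering (O1, C2, C3, C4, C4a … C8a) is used throughout.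

**Route**

Step 1
Reactants: 1 methyl 3,5-dihydroxy-4-methoxybenzoate
Product: 2 methyl 3,5-bis(tert-butyldimethylsilyloxy)-4-methoxybenzoate
Conditions: TBSCl (2.4 equiv), imidazole (5 equiv), DMF, rt
Reagents that add atoms: tert-butyldimethylsilyl chloride, CC(C)(C)[Si](C)(C)Cl
Why: Corey-type phenol silylation (TBSCl/imidazole) should cap both hydroxyls flanking the methoxy group, while the methyl ester and aryl methyl ether are inert and no stereocentre is involved.

Step 2
Reactants: 2 methyl 3,5-bis(tert-butyldimethylsilyloxy)-4-methoxybenzoate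
Product: 3 [3,5-bis(tert-butyldimethylsilyloxy)-4-methoxyphenyl]methanol
Conditions: DIBAL-H (2.5 equiv), CH2Cl2, −78 to 0 °C; Rochelle salt work-up
Reagents that add atoms: none
Why: DIBAL-H reduction of an aryl methyl ester to the benzyl alcohol is routine at low temperature, and aryl silyl ethers tolerate the hydride.

Step 3
Reactants: 3 [3,5-bis(tert-butyldimethylsilyloxy)-4-methoxyphenyl]methanol
Product: 4 3,5-bis(tert-butyldimethylsilyloxy)-4-methoxybenzaldehyde
Conditions: activated MnO2 (excess), CH2Cl2, rt
Reagents that add atoms: none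
Why: Activated MnO2 oxidises benzylic alcohols selectively under neutral conditions, so the aldehyde should form without over-oxidation or silyl loss.

Step 4
Reactants: 4 3,5-bis(tert-butyldimethylsilyloxy)-4-methoxybenzaldehyde; 5 vinylmagnesium bromide
Product: 6 racemic 1-[3,5-bis(tert-butyldimethylsilyloxy)-4-methoxyphenyl]prop-2-en-1-ol
Conditions: 5 (1.3 equiv, 1 M in THF), THF, −78 to −20 °C; aqueous quench
Reagents that add atoms: none
Why: Grignard 1,2-addition of the vinyl anion to a non-enolisable aryl aldehyde forms the future C2–C3 bond and gives the secondary allylic alcohol as a racemate, which is what the next step requires.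

Step 5
Reactants: 6 racemic 1-[3,5-bis(tert-butyldimethylsilyloxy)-4-methoxyphenyl]prop-2-en-1-ol
Product: 7 (S)-[3,5-bis(tert-butyldimethylsilyloxy)-4-methoxyphenyl][(2R)-oxiran-2-yl]methanol (erythro epoxy alcohol)
Conditions: Ti(OiPr)4 (0.2 equiv), L-(+)-diisopropyl tartrate (0.24 equiv), TBHP (0.55 equiv, anhydrous), 4 Å MS, CH2Cl2, −20 °C; chromatographic removal of the unreacted (S)-alcohol
Reagents that add atoms: tert-butyl hydroperoxide, CC(C)(C)OO
Why: Sharpless kinetic-resolution epoxidation: with L-(+)-DIPT the titanium–tartrate complex should epoxidise the (R)-alcohol much faster than the (S)-alcohol and deliver oxygen to the alkene face that gives the erythro epoxy alcohol, so the oxirane carbon becomes R by tartrate control and the carbinol carbon keeps the spatial arrangement of the (R)-alcohol (its descriptor becomes S only because oxiranyl now outranks aryl), while the slow (S)-alcohol stays behind.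

Step 6
Reactants: 8 phloroglucinol (benzene-1,3,5-triol)
Product: 9 3,5-bis(tert-butyldimethylsilyloxy)phenol
Conditions: TBSCl (2.0 equiv), imidazole (4 equiv), DMF, 0 °C to rt; chromatography
Reagents that add atoms: tert-butyldimethylsilyl chloride, CC(C)(C)[Si](C)(C)Cl
Why: Phenol silylation of the C3-symmetric triol with two equivalents of TBSCl should give a statistical mixture of mono-, bis- and tris-ethers from which the bis-ether is separated, stoichiometry being the only control needed because all three hydroxyls are equivalent.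

Step 7
Reactants: 7 (S)-[3,5-bis(tert-butyldimethylsilyloxy)-4-methoxyphenyl][(2R)-oxiran-2-yl]methanol; 9 3,5-bis(tert-butyldimethylsilyloxy)phenol
Product: 10 (2R)-2-{(R)-[3,5-bis(tert-butyldimethylsilyloxy)phenoxy][3,5-bis(tert-butyldimethylsilyloxy)-4-methoxyphenyl]methyl}oxirane (threo aryloxy epoxide)
Conditions: PPh3 (1.5 equiv), DIAD (1.5 equiv), 9 (1.3 equiv), toluene, 0 °C to rt
Reagents that add atoms: none
Why: Mitsunobu etherification: the phenol protonates the PPh3/DIAD betaine and its aryloxide displaces the benzylic alkoxyphosphonium group by SN2 with inversion (S to R), turning the erythro epoxy alcohol into the threo aryl ether that carries O1–C2, while the oxirane is a spectator under these neutral conditions and SN1 leakage should be limited because the para-methoxy group of ring B is twisted out of conjugation by its two ortho silyloxy neighbours.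

Step 8
Reactants: 10 (2R)-2-{(R)-[3,5-bis(tert-butyldimethylsilyloxy)phenoxy][3,5-bis(tert-butyldimethylsilyloxy)-4-methoxyphenyl]methyl}oxirane
Product: 11 (2R,3R)-5,7-bis(tert-butyldimethylsilyloxy)-2-[3,5-bis(tert-butyldimethylsilyloxy)-4-methoxyphenyl]-3,4-dihydro-2H-chromen-3-ol (tetra-O-TBS-4'-O-methylepigallocatechin)
Conditions: AuCl3 (5 mol %), AgOTf (15 mol %), 4 Å MS, CH2Cl2, 0 °C to rt
Reagents that add atoms: none
Why: The cationic gold(III) Lewis acid binds the oxirane oxygen and polarises the C4–O bond; C4a of the bis(silyloxy)phenoxy ring, ortho to O1 and ortho/para to both silyloxy groups, attacks the CH2 terminus in an SN2-like opening, and the arenium ion rearomatises by proton loss to leave the free 3-OH. The closest known reaction type is the gold- or Lewis-acid-catalysed intramolecular Friedel–Crafts cycloalkylation of aryl glycidyl ethers to 3-chromanols, which has also been applied to 1-aryl-substituted glycidyl aryl ethers to make flavan-3-ols. Ring C closes in the 6-endo-tet mode (attack at the distal oxirane carbon, so both oxirane carbons end up in the ring). No stereocentre is created: the C2–O1 and C3–O bonds are not broken, so the threo (R,R) ether maps onto the 2,3-cis (2R,3R) chromanol. The step needs 6-endo attack at C4 instead of 5-exo attack at C3, and no ionisation of the benzylic C2–O1 bond. The first is secured by the unhindered primary terminus and the geometry of π-attack through the O1 tether (the two ortho positions are equivalent, so only one regioisomer can arise); the second by the mild activator at low temperature and a B ring that stabilises a benzylic cation only weakly.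

Step 9
Reactants: 12 ferulic acid [(E)-3-(4-hydroxy-3-methoxyphenyl)prop-2-enoic acid]
Product: 14 (E)-3-[4-(tert-butyldimethylsilyloxy)-3-methoxyphenyl]prop-2-enoic acid (4-O-TBS-ferulic acid), via bis-TBS ferulate 13 (not isolated)
Conditions: TBSCl (2.3 equiv), imidazole (5 equiv), DMF, rt; then AcOH/THF/H2O, rt
Reagents that add atoms: tert-butyldimethylsilyl chloride, CC(C)(C)[Si](C)(C)Cl
Why: Silylation of both acidic hydroxyls followed by mild aqueous acid, which hydrolyses the very labile silyl ester but not the aryl silyl ether, is the standard way to a phenol-protected cinnamic acid and leaves the E-alkene untouched.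

Step 10
Reactants: 11 tetra-O-TBS-4'-O-methylepigallocatechin; 14 4-O-TBS-ferulic acid
Product: 15 (2R,3R)-5,7-bis(tert-butyldimethylsilyloxy)-2-[3,5-bis(tert-butyldimethylsilyloxy)-4-methoxyphenyl]-3,4-dihydro-2H-chromen-3-yl (E)-3-[4-(tert-butyldimethylsilyloxy)-3-methoxyphenyl]prop-2-enoate (penta-O-TBS ester)
Conditions: 14 (1.5 equiv), DCC (1.5 equiv), DMAP (0.3 equiv), CH2Cl2, 0 °C to rt
Reagents that add atoms: none
Why: Steglich esterification: DCC activates the acid as the O-acylisourea and DMAP relays it as the acylpyridinium ion to the secondary 3-OH, the C3–O bond is not broken so configuration is retained, and the silyl ethers and conjugated alkene are inert.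

Step 11
Reactants: 15 penta-O-TBS ester
Product: 16 4'-O-methylepigallocatechin-3-O-ferulate, (2R,3R)-5,7-dihydroxy-2-(3,5-dihydroxy-4-methoxyphenyl)-3,4-dihydro-2H-chromen-3-yl (E)-3-(4-hydroxy-3-methoxyphenyl)prop-2-enoate
Conditions: TBAF (6 equiv) premixed with AcOH (6 equiv), THF, 0 °C to rt, argon
Reagents that add atoms: none
Why: Fluoride-induced cleavage of the five aryl silyl ethers, buffered with acetic acid so that each phenoxide is protonated as it forms, should release the pentaphenol without cleaving or transesterifying the cinnamate, without touching the C=C bond and without epimerising C2 or C3.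

**Compound list**

1 | methyl 3,5-dihydroxy-4-methoxybenzoate | COC(=O)c1cc(O)c(OC)c(O)c1 | starting material
2 | methyl 3,5-bis(tert-butyldimethylsilyloxy)-4-methoxybenzoate | COC(=O)c1cc(O[Si](C)(C)C(C)(C)C)c(OC)c(O[Si](C)(C)C(C)(C)C)c1 | intermediate
3 | [3,5-bis(tert-butyldimethylsilyloxy)-4-methoxyphenyl]methanol | OCc1cc(O[Si](C)(C)C(C)(C)C)c(OC)c(O[Si](C)(C)C(C)(C)C)c1 | intermediate
4 | 3,5-bis(tert-butyldimethylsilyloxy)-4-methoxybenzaldehyde | O=Cc1cc(O[Si](C)(C)C(C)(C)C)c(OC)c(O[Si](C)(C)C(C)(C)C)c1 | intermediate
5 | vinylmagnesium bromide | C=C[Mg]Br | starting material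
6 | racemic 1-[3,5-bis(tert-butyldimethylsilyloxy)-4-methoxyphenyl]prop-2-en-1-ol | C=CC(O)c1cc(O[Si](C)(C)C(C)(C)C)c(OC)c(O[Si](C)(C)C(C)(C)C)c1 | intermediate
7 | (S)-[3,5-bis(tert-butyldimethylsilyloxy)-4-methoxyphenyl][(2R)-oxiran-2-yl]methanol | C1O[C@H]1[C@@H](O)c1cc(O[Si](C)(C)C(C)(C)C)c(OC)c(O[Si](C)(C)C(C)(C)C)c1 | intermediate
8 | phloroglucinol | Oc1cc(O)cc(O)c1 | starting material
9 | 3,5-bis(tert-butyldimethylsilyloxy)phenol | Oc1cc(O[Si](C)(C)C(C)(C)C)cc(O[Si](C)(C)C(C)(C)C)c1 | intermediate
10 | (2R)-2-{(R)-[3,5-bis(tert-butyldimethylsilyloxy)phenoxy][3,5-bis(tert-butyldimethylsilyloxy)-4-methoxyphenyl]methyl}oxirane | C1O[C@H]1[C@H](Oc2cc(O[Si](C)(C)C(C)(C)C)cc(O[Si](C)(C)C(C)(C)C)c2)c2cc(O[Si](C)(C)C(C)(C)C)c(OC)c(O[Si](C)(C)C(C)(C)C)c2 | intermediate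
11 | (2R,3R)-5,7-bis(tert-butyldimethylsilyloxy)-2-[3,5-bis(tert-butyldimethylsilyloxy)-4-methoxyphenyl]-3,4-dihydro-2H-chromen-3-ol | O[C@@H]1Cc2c(O[Si](C)(C)C(C)(C)C)cc(O[Si](C)(C)C(C)(C)C)cc2O[C@@H]1c1cc(O[Si](C)(C)C(C)(C)C)c(OC)c(O[Si](C)(C)C(C)(C)C)c1 | intermediate
12 | ferulic acid | COc1cc(/C=C/C(=O)O)ccc1O | starting material
13 | tert-butyldimethylsilyl (E)-3-[4-(tert-butyldimethylsilyloxy)-3-methoxyphenyl]prop-2-enoate | COc1cc(/C=C/C(=O)O[Si](C)(C)C(C)(C)C)ccc1O[Si](C)(C)C(C)(C)C | intermediate
14 | (E)-3-[4-(tert-butyldimethylsilyloxy)-3-methoxyphenyl]prop-2-enoic acid | COc1cc(/C=C/C(=O)O)ccc1O[Si](C)(C)C(C)(C)C | intermediate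
15 | (2R,3R)-5,7-bis(tert-butyldimethylsilyloxy)-2-[3,5-bis(tert-butyldimethylsilyloxy)-4-methoxyphenyl]-3,4-dihydro-2H-chromen-3-yl (E)-3-[4-(tert-butyldimethylsilyloxy)-3-methoxyphenyl]prop-2-enoate | COc1cc(/C=C/C(=O)O[C@@H]2Cc3c(O[Si](C)(C)C(C)(C)C)cc(O[Si](C)(C)C(C)(C)C)cc3O[C@@H]2c2cc(O[Si](C)(C)C(C)(C)C)c(OC)c(O[Si](C)(C)C(C)(C)C)c2)ccc1O[Si](C)(C)C(C)(C)C | intermediate
16 | 4'-O-methylepigallocatechin-3-O-ferulate | COc1cc(/C=C/C(=O)O[C@@H]2Cc3c(O)cc(O)cc3O[C@@H]2c2cc(O)c(OC)c(O)c2)ccc1O | target

**Step count and risks**

Total: 11 steps, of which steps 6 and 9 are one-step side branches. Longest linear sequence: 9 steps (steps 1–5, 7, 8, 10, 11; compounds 1 → 2 → 3 → 4 → 6 → 7 → 10 → 11 → 15 → 16).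

Steps most likely to fail:

Step 8 (ring closure). The Lewis acid, or adventitious triflic acid, may strip the ring-A silyl ethers, or the silyloxy-substituted ring may be too weak a π-nucleophile, so that halide or triflate opening or hydride-shift rearrangement of the oxirane outruns C4–C4a bond formation. The fallback sets out from 7 and returns at 11. Mitsunobu etherification of 7 with commercial 3,5-bis(benzyloxy)phenol (PPh3, DIAD, toluene) would give the ring-A dibenzyl threo aryloxy epoxide F1. The same gold-catalysed closure, now on the alkyl-ether substitution pattern for which it is established, would give the 5,7-di-O-benzyl chromanol F2. Hydrogenolysis (H2, Pd(OH)2/C, EtOAc) would free the two ring-A phenols without touching the B-ring silyl ethers and give the chromane-3,5,7-triol F3. Treatment with TBSCl (2.1 equiv) and imidazole in DMF at 0 °C, which silylates phenols far faster than the hindered secondary 3-OH, would then return 11.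

Step 5 (kinetic-resolution epoxidation). A monosubstituted alkene is epoxidised slowly by the titanium–tartrate complex, so conversion may stall or the rate difference between the enantiomers may be too small for a clean resolution, and long exposure to titanium alkoxide may open the product oxirane. The fallback sets out from 6 and returns at 7. Lipase-catalysed acylation (Novozym 435, vinyl acetate, MTBE, rt) should acetylate the (R)-alcohol (Kazlauskas rule, aryl as the large group) to give the (R)-allylic acetate F4, separable from the unreacted (S)-alcohol. DIBAL-H at −78 °C, which spares aryl silyl ethers where methanolic carbonate would not, would release the (R)-allylic alcohol F5. Epoxidation of this single enantiomer with Ti(OiPr)4/L-(+)-DIPT/TBHP in the matched sense would then give 7; it can be driven to full conversion with stoichiometric titanium because nothing depends on a rate ratio any more.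

Step 7 (Mitsunobu etherification). The hindered benzylic alkoxyphosphonium ion may form slowly and then be intercepted by the reduced azodicarboxylate or collapse by elimination, because the bulky, weakly acidic phenol is a poor partner; little ether would form and inversion would be eroded. The fallback sets out from 7 and 9 and returns at 10. Compound 7 would be converted with retention into its benzylic methanesulfonate F6 (MsCl, Et3N, CH2Cl2, −20 °C). This would be displaced without purification by the pre-formed potassium salt of 9 (KHMDS, 18-crown-6, toluene, 0 °C to rt), an SN2 Williamson etherification that inverts the benzylic carbon and gives 10.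

**Further compounds**

F1 | step 8 | (2R)-2-{(R)-[3,5-bis(benzyloxy)phenoxy][3,5-bis(tert-butyldimethylsilyloxy)-4-methoxyphenyl]methyl}oxirane | C1O[C@H]1[C@H](Oc2cc(OCc3ccccc3)cc(OCc3ccccc3)c2)c2cc(O[Si](C)(C)C(C)(C)C)c(OC)c(O[Si](C)(C)C(C)(C)C)c2
F2 | step 8 | (2R,3R)-5,7-bis(benzyloxy)-2-[3,5-bis(tert-butyldimethylsilyloxy)-4-methoxyphenyl]-3,4-dihydro-2H-chromen-3-ol | O[C@@H]1Cc2c(OCc3ccccc3)cc(OCc3ccccc3)cc2O[C@@H]1c1cc(O[Si](C)(C)C(C)(C)C)c(OC)c(O[Si](C)(C)C(C)(C)C)c1
F3 | step 8 | (2R,3R)-2-[3,5-bis(tert-butyldimethylsilyloxy)-4-methoxyphenyl]-3,4-dihydro-2H-chromene-3,5,7-triol | O[C@@H]1Cc2c(O)cc(O)cc2O[C@@H]1c1cc(O[Si](C)(C)C(C)(C)C)c(OC)c(O[Si](C)(C)C(C)(C)C)c1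
F4 | step 5 | (R)-1-[3,5-bis(tert-butyldimethylsilyloxy)-4-methoxyphenyl]prop-2-en-1-yl acetate | C=C[C@@H](OC(C)=O)c1cc(O[Si](C)(C)C(C)(C)C)c(OC)c(O[Si](C)(C)C(C)(C)C)c1
F5 | step 5 | (R)-1-[3,5-bis(tert-butyldimethylsilyloxy)-4-methoxyphenyl]prop-2-en-1-ol | C=C[C@@H](O)c1cc(O[Si](C)(C)C(C)(C)C)c(OC)c(O[Si](C)(C)C(C)(C)C)c1
F6 | step 7 | (S)-[3,5-bis(tert-butyldimethylsilyloxy)-4-methoxyphenyl][(2R)-oxiran-2-yl]methyl methanesulfonate | C1O[C@H]1[C@@H](OS(C)(=O)=O)c1cc(O[Si](C)(C)C(C)(C)C)c(OC)c(O[Si](C)(C)C(C)(C)C)c1
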